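| setting | autumn | midnight | summer |
|---|---|---|---|
| substrate | 0.80 M | 0.80 M | 0.80 M |
| time | 12 s |  |  |
| remark | a closed flask charged with all of it at once and left for 12 s | one stirred flow tank at steady state, fed with the mixture as stated, mean residence time 120 s | one stirred flow tank at steady state, fed with the mixture as stated, mean residence time 12 s |

    substrate ⇌ intermediate A (K1 = 2.2, k1 = 0.12 s⁻¹)
    intermediate A → intermediate B (k2 = 0.035 s⁻¹)
    intermediate B → target (k3 = 0.0038 s⁻¹)
    substrate → target (k4 = 0.095 s⁻¹)
    substrate + intermediate B → side product (k5 = 0.19 M⁻¹ s⁻¹)

- percent here means substrate units held: one side product counts as two
- the stated concentrations are those of everything mixed, before any reaction; amounts are the same in each set-up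
- run time (autumn): 12 s

- the set-up with the highest share of target in all that became target or side product, at the outlet or at the end ("none" if the first two lie within 2 percentage points) (autumn / midnight / summer / none)
- share of target in all that became target or side product, at the outlet or at the end, autumn
- share of target in all that became target or side product, at the outlet or at the end, midnight
- share of target in all that became target or side product, at the outlet or at the end, summer

Intermediate B is the species to watch. The direct route to target and the route to side product both spend substrate at first order, so substrate cancels from their ratio. Drop the slow third step, which adds a little target, and write B for the concentration of intermediate B. Then define the break-even level H, the concentration of intermediate B at which the two routes take equal substrate units, as the direct constant over twice the side-product constant: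

H = 0.250 M
instantaneous share of target (the selectivity) = H/(H + B)

Now take the two extremes. With B at zero the share is 100%. In a tank, substrate reacts at the outlet level of B, so balance each species there, leaving the side-product step out of the substrate balance:

summer: intermediate A/substrate = 0.694, substrate 0.256 M, B = 0.0458 M, share 84.5%
midnight: intermediate A/substrate = 1.23, substrate 0.0426 M, B = 0.0904 M, share 73.4%

The closed flask of autumn lies between these cases. Its B starts at zero and cannot pass the level reached if the first step's share of substrate sat as intermediate A from the start:

cap = 0.153 M

Held at that cap for the whole run, the share is 62.0%, a floor too low to rank the flasks. But substrate halves by its forward steps, the way back not counted, in 3.22 s, earlier than 12 s, so take the B of that moment as a rough estimate of what substrate meets. The same ceiling curve gives B = 0.0476 M there, and a share of 84.0%. That curve starts intermediate A at its full level, so it overstates B, and I therefore put autumn first, as an estimate and not a bound, without a figure as sharp as the forecast's.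

The forecast gives 92% for autumn, 76% for midnight and 85% for summer, with autumn best, since intermediate B “builds up only as substrate is depleted”.

The simulation gives 92.9%, 76.2% and 84.9%, with autumn best. In autumn at 12.0 s, side product 3.42% over target 45.0%, times H, reads as an effective B of 2.38% of the charge. That is a quarter of the 8.90% then standing. Carry the same fraction to autumn left until 30 s, where intermediate B stands at 17.9%: the effective level becomes 4.78% and the share 86.7%. That flask gives 87.2%.

The numbers were drawn at random within sensible limits; no experiment stands behind them.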